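The route rests on cutting the C9–C10 bond of ring B (labdane numbering). The feature exploited is the quaternary C10 at the fusion of ring A (C1–C5, C10) and ring B (C5–C10), whose axial methyl C20 lies syn to the axial C4 methyl: an exocyclic C10=C20 methylene already contains that methyl carbon. Hydrogen-atom transfer from an iron hydride turns it into the tertiary C10 radical, which closes ring B 6-exo onto C9 of an ynoate, forming the C9–C10 bond, the quaternary centre and the trans fusion at once. The precursor is an enantiopure ring A methylenecyclohexane (C4, C5 set) whose C5 chain ends in a C8 dioxolane and an ethyl ynoate.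

Key step: step 17

Remark: locants follow labdane numbering (C18 = oxygenated carbon on C4, C20 = C10 methyl); 26 is drawn with the ester cis to C8, and the other alkene geometry, should it form, would converge with it at step 22.

Step 1
Reactants: 1 pent-4-yn-1-ol
Product: 2 tert-butyl(dimethyl)(pent-4-yn-1-yloxy)silane
Conditions: TBSCl, imidazole, DMF, 0 °C → rt
Reagents that add atoms: tert-butyl(chloro)dimethylsilane CC(C)(C)[Si](C)(C)Cl
Why: Imidazole-assisted silylation masks the hydroxyl proton, which would otherwise quench the organocopper reagent of the next step.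

Step 2
Reactants: 2 tert-butyl(dimethyl)(pent-4-yn-1-yloxy)silane; 3 (trimethylsilyl)methylmagnesium chloride
Product: 5 tert-butyl{[(4Z)-5-iodo-4-[(trimethylsilyl)methyl]pent-4-en-1-yl]oxy}dimethylsilane, via alkenylcopper 4 (not isolated)
Conditions: 3, CuBr·SMe2, Et2O/Me2S, −30 → 0 °C; then I2, THF, −78 → 0 °C
Reagents that add atoms: iodine II
Why: Syn-carbocupration of the terminal alkyne by (trimethylsilyl)methylcopper puts the CH2SiMe3 group on the internal carbon (future C10) and copper on the terminal carbon (future C5), and iodinolysis with retention gives the (Z)-iodide, the geometry later needed for an equatorial C5 chain.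

Step 3
Reactants: 5 tert-butyl{[(4Z)-5-iodo-4-[(trimethylsilyl)methyl]pent-4-en-1-yl]oxy}dimethylsilane
Product: 6 (4Z)-5-iodo-4-[(trimethylsilyl)methyl]pent-4-en-1-ol
Conditions: n-Bu4NF, THF, 0 °C
Reagents that add atoms: none
Why: Fluoride cleaves the primary silyl ether at 0 °C, conditions under which an allylsilane without an electrophilic partner and a vinyl iodide are stable.

Step 4
Reactants: 6 (4Z)-5-iodo-4-[(trimethylsilyl)methyl]pent-4-en-1-ol; 7 ethyl 2-(triphenylphosphoranylidene)propanoate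
Product: 9 ethyl (2E,6Z)-7-iodo-2-methyl-6-[(trimethylsilyl)methyl]hepta-2,6-dienoate, via aldehyde 8 (not isolated)
Conditions: Dess–Martin periodinane, CH2Cl2, 0 °C → rt; then 7, rt
Reagents that add atoms: none
Why: Dess–Martin oxidation gives the aldehyde, which is trapped in the same flask by the stabilized ylide in an (E)-selective Wittig olefination, so the volatile aldehyde need not be handled.

Step 5
Reactants: 9 ethyl (2E,6Z)-7-iodo-2-methyl-6-[(trimethylsilyl)methyl]hepta-2,6-dienoate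
Product: 10 (2E,6Z)-7-iodo-2-methyl-6-[(trimethylsilyl)methyl]hepta-2,6-dien-1-ol
Conditions: i-Bu2AlH, CH2Cl2, −78 °C
Reagents that add atoms: none
Why: i-Bu2AlH reduces the conjugated ester by 1,2-addition to the (E)-allylic alcohol and leaves the vinyl iodide and the allylsilane untouched at −78 °C.

Step 6
Reactants: 10 (2E,6Z)-7-iodo-2-methyl-6-[(trimethylsilyl)methyl]hepta-2,6-dien-1-ol; 11 (3-ethoxy-3-oxopropyl)zinc bromide
Product: 12 ethyl (4Z,8E)-10-hydroxy-9-methyl-5-[(trimethylsilyl)methyl]deca-4,8-dienoate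
Conditions: 11 (slow addition), Pd(OAc)2 (cat.), SPhos (cat.), THF, 25 °C
Reagents that add atoms: none
Why: Negishi sp2–sp3 coupling of the alkenyl iodide with the zinc homoenolate proceeds with retention of alkene geometry and tolerates the free hydroxyl, because alkylzinc halides are protonated only slowly by alcohols.

Step 7
Reactants: 12 ethyl (4Z,8E)-10-hydroxy-9-methyl-5-[(trimethylsilyl)methyl]deca-4,8-dienoate
Product: 13 ethyl (4Z)-7-[(2R,3R)-3-(hydroxymethyl)-3-methyloxiran-2-yl]-5-[(trimethylsilyl)methyl]hept-4-enoate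
Conditions: Ti(OiPr)4 (cat.), D-(−)-diethyl tartrate (cat.), t-BuOOH, 4 Å molecular sieves, CH2Cl2, −20 °C
Reagents that add atoms: tert-butyl hydroperoxide CC(C)(C)OO
Why: Sharpless asymmetric epoxidation with the D-(−)-tartrate delivers oxygen to one face of the (E)-allylic alcohol, setting the (2R,3R)-epoxide (future C4 and C3), while the allylsilane alkene, which has no directing hydroxyl, is not epoxidized.

Step 8
Reactants: 13 ethyl (4Z)-7-[(2R,3R)-3-(hydroxymethyl)-3-methyloxiran-2-yl]-5-[(trimethylsilyl)methyl]hept-4-enoate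
Product: 14 ethyl (4Z)-7-[(2R,3R)-3-({[tert-butyl(diphenyl)silyl]oxy}methyl)-3-methyloxiran-2-yl]-5-[(trimethylsilyl)methyl]hept-4-enoate
Conditions: TBDPSCl, imidazole, CH2Cl2, 0 °C → rt
Reagents that add atoms: tert-butyl(chloro)diphenylsilane CC(C)(C)[Si](Cl)(c1ccccc1)c1ccccc1
Why: Silylation of the primary hydroxyl installs the robust C18 silyl ether that is carried to step 23 and removes a free hydroxyl before the Lewis-acid step.

Step 9
Reactants: 14 ethyl (4Z)-7-[(2R,3R)-3-({[tert-butyl(diphenyl)silyl]oxy}methyl)-3-methyloxiran-2-yl]-5-[(trimethylsilyl)methyl]hept-4-enoate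
Product: 15 ethyl 3-[(1S,2S,3R)-2-({[tert-butyl(diphenyl)silyl]oxy}methyl)-3-hydroxy-2-methyl-6-methylidenecyclohexyl]propanoate
Conditions: MeAlCl2, CH2Cl2, −78 °C
Reagents that add atoms: none
Why: In this epoxy-allylsilane cation–olefin cyclization the Lewis acid opens the epoxide at its tertiary carbon with inversion while the allylsilane attacks through a chair transition state, so C4 follows from the epoxide, C5 from the (Z)-alkene geometry (chain equatorial, H-5 axial and trans to the C4 methyl), and loss of silicon fixes the exocyclic C10 methylene.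

Step 10
Reactants: 15 ethyl 3-[(1S,2S,3R)-2-({[tert-butyl(diphenyl)silyl]oxy}methyl)-3-hydroxy-2-methyl-6-methylidenecyclohexyl]propanoate
Product: 16 ethyl 3-[(1S,2S,3R)-2-({[tert-butyl(diphenyl)silyl]oxy}methyl)-2-methyl-6-methylidene-3-(phenoxycarbonothioyloxy)cyclohexyl]propanoate
Conditions: PhOC(S)Cl, pyridine, DMAP (cat.), CH2Cl2, rt
Reagents that add atoms: O-phenyl chlorothionoformate S=C(Cl)Oc1ccccc1
Why: Acylation of the hindered equatorial C3 hydroxyl under nucleophilic catalysis gives the thionocarbonate needed for radical deoxygenation without exposing the ester to strong base.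

Step 11
Reactants: 16 ethyl 3-[(1S,2S,3R)-2-({[tert-butyl(diphenyl)silyl]oxy}methyl)-2-methyl-6-methylidene-3-(phenoxycarbonothioyloxy)cyclohexyl]propanoate
Product: 17 ethyl 3-[(1S,2S)-2-({[tert-butyl(diphenyl)silyl]oxy}methyl)-2-methyl-6-methylidenecyclohexyl]propanoate
Conditions: n-Bu3SnH, AIBN (cat.), toluene, 90 °C
Reagents that add atoms: none
Why: In this Barton–McCombie deoxygenation the stannyl radical adds to sulfur, the secondary C3 radical released by β-scission is reduced by the tin hydride, and the ester, the silyl ether and the unactivated methylene group are inert.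

Step 12
Reactants: 17 ethyl 3-[(1S,2S)-2-({[tert-butyl(diphenyl)silyl]oxy}methyl)-2-methyl-6-methylidenecyclohexyl]propanoate
Product: 18 3-[(1S,2S)-2-({[tert-butyl(diphenyl)silyl]oxy}methyl)-2-methyl-6-methylidenecyclohexyl]-N-methoxy-N-methylpropanamide
Conditions: MeNH(OMe)·HCl, i-PrMgCl, THF, −20 °C
Reagents that add atoms: N,O-dimethylhydroxylamine hydrochloride CNOC.Cl
Why: Direct aminolysis of the unhindered ethyl ester by the chloromagnesium amide of N,O-dimethylhydroxylamine gives the Weinreb amide.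

Step 13
Reactants: 18 3-[(1S,2S)-2-({[tert-butyl(diphenyl)silyl]oxy}methyl)-2-methyl-6-methylidenecyclohexyl]-N-methoxy-N-methylpropanamide; 19 lithium (trimethylsilyl)acetylide
Product: 20 5-[(1S,2S)-2-({[tert-butyl(diphenyl)silyl]oxy}methyl)-2-methyl-6-methylidenecyclohexyl]-1-(trimethylsilyl)pent-1-yn-3-one
Conditions: 19, THF, −78 → 0 °C; then cold aq. NH4Cl
Reagents that add atoms: none
Why: In this Weinreb ketone synthesis the acetylide adds once because the chelated tetrahedral intermediate survives until work-up, and the silyl cap keeps the ynone from acting as a Michael acceptor.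

Step 14
Reactants: 20 5-[(1S,2S)-2-({[tert-butyl(diphenyl)silyl]oxy}methyl)-2-methyl-6-methylidenecyclohexyl]-1-(trimethylsilyl)pent-1-yn-3-one
Product: 21 tert-butyl{[(1S,2S)-1-methyl-3-methylidene-2-(2-{2-[(trimethylsilyl)ethynyl]-1,3-dioxolan-2-yl}ethyl)cyclohexyl]methoxy}diphenylsilane
Conditions: (Me3SiOCH2)2, Me3SiOTf (cat.), CH2Cl2, −78 → −20 °C; then pyridine
Reagents that add atoms: 1,2-bis(trimethylsilyloxy)ethane C[Si](C)(C)OCCO[Si](C)(C)C
Why: Aprotic (Noyori-type) ketalization at low temperature converts the ynone into the dioxolane without isomerizing the exocyclic alkene and without conjugate addition of an alcohol to the alkyne.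

Step 15
Reactants: 21 tert-butyl{[(1S,2S)-1-methyl-3-methylidene-2-(2-{2-[(trimethylsilyl)ethynyl]-1,3-dioxolan-2-yl}ethyl)cyclohexyl]methoxy}diphenylsilane
Product: 22 tert-butyl({(1S,2S)-2-[2-(2-ethynyl-1,3-dioxolan-2-yl)ethyl]-1-methyl-3-methylidenecyclohexyl}methoxy)diphenylsilane
Conditions: K2CO3, MeOH, rt
Reagents that add atoms: none
Why: Mild basic methanolysis cleaves the alkynyl C–Si bond, and the ketal and the tert-butyldiphenylsilyl ether are stable to K2CO3 in methanol.

Step 16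
Reactants: 22 tert-butyl({(1S,2S)-2-[2-(2-ethynyl-1,3-dioxolan-2-yl)ethyl]-1-methyl-3-methylidenecyclohexyl}methoxy)diphenylsilane; 23 ethyl chloroformate
Product: 25 ethyl 3-{2-[2-((1S,2S)-2-({[tert-butyl(diphenyl)silyl]oxy}methyl)-2-methyl-6-methylidenecyclohexyl)ethyl]-1,3-dioxolan-2-yl}prop-2-ynoate, via lithium acetylide 24 (not isolated)
Conditions: n-BuLi, THF, −78 °C; then 23, −78 → −20 °C
Reagents that add atoms: none
Why: Deprotonation of the terminal alkyne and C-acylation of the acetylide with the chloroformate is the standard way to a 4,4-dialkoxy-2-ynoate, since the corresponding 4-oxo-2-ynoate cannot be ketalized cleanly.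

Step 17
Reactants: 25 ethyl 3-{2-[2-((1S,2S)-2-({[tert-butyl(diphenyl)silyl]oxy}methyl)-2-methyl-6-methylidenecyclohexyl)ethyl]-1,3-dioxolan-2-yl}prop-2-ynoate
Product: 26 ethyl (2Z)-[(4a'S,5'S,8a'R)-5'-({[tert-butyl(diphenyl)silyl]oxy}methyl)-5',8a'-dimethyloctahydro-1'H-spiro[1,3-dioxolane-2,2'-naphthalen]-1'-ylidene]acetate
Conditions: Fe(acac)3 (0.3 equiv), PhSiH3 (2.5 equiv), EtOH (degassed, 0.02 M), 60 °C
Reagents that add atoms: none
Why: Fe(acac)3 and PhSiH3 form an iron hydride that transfers a hydrogen atom to the electron-rich C20 methylene carbon and not to the electron-poor ynoate, giving the nucleophilic tertiary C10 radical with its methyl already in place. The radical adds to C9, the β-carbon of the ynoate, and the resulting α-ester vinyl radical is reduced and protonated by ethanol (matched to the ethyl ester), so the step is a metal-hydride hydrogen-atom-transfer Giese cyclization, a known reaction type for alkenes tethered to enoates and, less often, ynoates. Ring B closes in the 6-exo-dig mode through the new C9–C10 bond, the 7-endo alternative at C11 being polarity-mismatched. The only new stereocentre, C10, is controlled by the ring A chair: C9 bonds on the face of H-5 through a chair-like transition state with the C5 tether equatorial, because bonding on the other face would be 1,3-diaxial to the axial C4 methyl, so the fusion is trans and the new methyl axial (10R). The step needs chemoselective hydrogen delivery, attack at C9 only and trans fusion; the alkene/ynoate polarity difference, the dioxolane (which leaves the ester as the only group polarizing the alkyne) and the axial C4 methyl secure these.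

Step 18
Reactants: 26 ethyl (2Z)-[(4a'S,5'S,8a'R)-5'-({[tert-butyl(diphenyl)silyl]oxy}methyl)-5',8a'-dimethyloctahydro-1'H-spiro[1,3-dioxolane-2,2'-naphthalen]-1'-ylidene]acetate
Product: 27 (2Z)-2-[(4a'S,5'S,8a'R)-5'-({[tert-butyl(diphenyl)silyl]oxy}methyl)-5',8a'-dimethyloctahydro-1'H-spiro[1,3-dioxolane-2,2'-naphthalen]-1'-ylidene]ethan-1-ol
Conditions: i-Bu2AlH, CH2Cl2, −78 °C
Reagents that add atoms: none
Why: i-Bu2AlH reduces the enoate by 1,2-addition to the allylic C12 alcohol, and the ketal and the silyl ether are stable to the reagent.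

Step 19
Reactants: 27 (2Z)-2-[(4a'S,5'S,8a'R)-5'-({[tert-butyl(diphenyl)silyl]oxy}methyl)-5',8a'-dimethyloctahydro-1'H-spiro[1,3-dioxolane-2,2'-naphthalen]-1'-ylidene]ethan-1-ol
Product: 28 C12 tert-butyldiphenylsilyl ether of 27 (C12 and C18 both silylated; C8 dioxolane)
Conditions: TBDPSCl, imidazole, DMF, rt
Reagents that add atoms: tert-butyl(chloro)diphenylsilane CC(C)(C)[Si](Cl)(c1ccccc1)c1ccccc1
Why: Silylation of the primary allylic hydroxyl prevents it from closing onto C8 to a hemiketal and then a furan when the ketone is unmasked.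

Step 20
Reactants: 28 C12 tert-butyldiphenylsilyl ether of 27
Product: 29 (1Z,4aS,5S,8aR)-1-(2-{[tert-butyl(diphenyl)silyl]oxy}ethylidene)-5-({[tert-butyl(diphenyl)silyl]oxy}methyl)-5,8a-dimethyloctahydronaphthalen-2(1H)-one
Conditions: 1 M aq. HCl, THF, rt
Reagents that add atoms: water O
Why: Acid-catalysed hydrolysis of the allylic dioxolane gives the conjugated C8 enone, while both tert-butyldiphenylsilyl ethers survive dilute aqueous acid.

Step 21
Reactants: 29 (1Z,4aS,5S,8aR)-1-(2-{[tert-butyl(diphenyl)silyl]oxy}ethylidene)-5-({[tert-butyl(diphenyl)silyl]oxy}methyl)-5,8a-dimethyloctahydronaphthalen-2(1H)-one; 30 methyllithium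
Product: 31 (1Z,2R,4aS,5S,8aR)-1-(2-{[tert-butyl(diphenyl)silyl]oxy}ethylidene)-5-({[tert-butyl(diphenyl)silyl]oxy}methyl)-2,5,8a-trimethyldecahydronaphthalen-2-ol
Conditions: 30, CeCl3, THF, −78 °C
Reagents that add atoms: none
Why: The organocerium reagent adds 1,2 to the enone without enolization and approaches C8 equatorially, because the axial trajectory is blocked by the axial C10 methyl, so the new hydroxyl is axial and syn to that methyl (8R).

Step 22
Reactants: 31 (1Z,2R,4aS,5S,8aR)-1-(2-{[tert-butyl(diphenyl)silyl]oxy}ethylidene)-5-({[tert-butyl(diphenyl)silyl]oxy}methyl)-2,5,8a-trimethyldecahydronaphthalen-2-ol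
Product: 32 (1R,2R,4aS,5S,8aR)-1-(2-{[tert-butyl(diphenyl)silyl]oxy}ethyl)-5-({[tert-butyl(diphenyl)silyl]oxy}methyl)-2,5,8a-trimethyldecahydronaphthalen-2-ol
Conditions: H2 (1 atm), [Ir(cod)(PCy3)(py)]PF6 (cat.), CH2Cl2, rt
Reagents that add atoms: none
Why: In this hydroxyl-directed homogeneous hydrogenation the cationic iridium catalyst binds the axial tertiary C8 hydroxyl and delivers hydrogen to the same face of the C9=C11 alkene, so H-9 ends syn to the hydroxyl and the C10 methyl and the side chain axial (9R).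

Step 23
Reactants: 32 (1R,2R,4aS,5S,8aR)-1-(2-{[tert-butyl(diphenyl)silyl]oxy}ethyl)-5-({[tert-butyl(diphenyl)silyl]oxy}methyl)-2,5,8a-trimethyldecahydronaphthalen-2-ol
Product: 33 (1R,2R,4aS,5S,8aR)-1-(2-hydroxyethyl)-5-(hydroxymethyl)-2,5,8a-trimethyldecahydronaphthalen-2-ol
Conditions: n-Bu4NF, THF, rt → 50 °C
Reagents that add atoms: none
Why: Excess fluoride removes both tert-butyldiphenylsilyl ethers, the neopentyl C18 ether needing gentle warming.

Step 24
Reactants: 33 (1R,2R,4aS,5S,8aR)-1-(2-hydroxyethyl)-5-(hydroxymethyl)-2,5,8a-trimethyldecahydronaphthalen-2-ol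
Product: 34 (1R,2R,4aS,5S,8aR)-5-(hydroxymethyl)-1-(2-iodoethyl)-2,5,8a-trimethyldecahydronaphthalen-2-ol
Conditions: I2 (1.1 equiv), PPh3, imidazole, CH2Cl2, 0 °C
Reagents that add atoms: iodine II
Why: Appel-type iodination selects the unhindered primary C12 hydroxyl over the neopentyl C18 and tertiary C8 hydroxyls, and the trans-diaxial relation of the C8 hydroxyl to the C9 chain rules out closure to a tetrahydrofuran.

Step 25
Reactants: 34 (1R,2R,4aS,5S,8aR)-5-(hydroxymethyl)-1-(2-iodoethyl)-2,5,8a-trimethyldecahydronaphthalen-2-ol; 35 2-chlorobuta-1,3-diene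
Product: 36 (1R,2R,4aS,5S,8aR)-5-(hydroxymethyl)-2,5,8a-trimethyl-1-(3-methylidenepent-4-en-1-yl)decahydronaphthalen-2-ol
Conditions: 35, Mg, ZnCl2 (cat.), THF, reflux; then 34, Li2CuCl4 (cat.), THF, 0 °C → rt
Reagents that add atoms: none
Why: Copper-catalysed sp3–sp2 coupling (Kochi type) of the primary iodide with the dienyl Grignard reagent, used in excess because two equivalents are consumed by the hydroxyls, installs the 2-substituted 1,3-butadiene.

Step 26
Reactants: 36 (1R,2R,4aS,5S,8aR)-5-(hydroxymethyl)-2,5,8a-trimethyl-1-(3-methylidenepent-4-en-1-yl)decahydronaphthalen-2-ol; 37 [bis(2,2,2-trifluoroethoxy)phosphoryl]acetic acid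
Product: 38 C18 [bis(2,2,2-trifluoroethoxy)phosphoryl]acetate of 36
Conditions: 37, EDC·HCl, DMAP (cat.), CH2Cl2, 0 °C → rt
Reagents that add atoms: none
Why: Carbodiimide-mediated (Steglich) esterification acylates the primary C18 hydroxyl and leaves the tertiary C8 hydroxyl untouched.

Step 27
Reactants: 38 C18 [bis(2,2,2-trifluoroethoxy)phosphoryl]acetate of 36; 39 4-{[tert-butyl(dimethyl)silyl]oxy}benzaldehyde
Product: 41 C18 (2Z)-3-(4-{[tert-butyl(dimethyl)silyl]oxy}phenyl)prop-2-enoate of 36, via phosphonate carbanion 40 (not isolated)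
Conditions: KN(SiMe3)2 (1.0 equiv), 18-crown-6, THF, −78 °C; then 39, −78 °C
Reagents that add atoms: none
Why: In this Still–Gennari olefination the electron-poor bis(trifluoroethyl)phosphonate anion with a dissociated potassium counter-ion eliminates quickly from the kinetic adduct and so gives the (Z)-cinnamate.

Step 28
Reactants: 41 C18 (2Z)-3-(4-{[tert-butyl(dimethyl)silyl]oxy}phenyl)prop-2-enoate of 36
Product: 42 [(1S,4aR,5R,6R,8aS)-6-hydroxy-1,4a,6-trimethyl-5-(3-methylidenepent-4-en-1-yl)decahydronaphthalen-1-yl]methyl (2Z)-3-(4-hydroxyphenyl)prop-2-enoate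
Conditions: n-Bu4NF, AcOH, THF, 0 °C, exclusion of light
Reagents that add atoms: none
Why: Buffered fluoride cleaves the aryl silyl ether rapidly at 0 °C, conditions under which the (Z)-enoate, the diene and the tertiary alcohol are stable.

Compound list
1 | pent-4-yn-1-ol | OCCCC#C | starting material
2 | tert-butyl(dimethyl)(pent-4-yn-1-yloxy)silane | C#CCCCO[Si](C)(C)C(C)(C)C | intermediate
3 | (trimethylsilyl)methylmagnesium chloride | C[Si](C)(C)C[Mg]Cl | starting material
4 | {(1Z)-5-{[tert-butyl(dimethyl)silyl]oxy}-2-[(trimethylsilyl)methyl]pent-1-en-1-yl}copper | [Cu]/C=C(\C[Si](C)(C)C)CCCO[Si](C)(C)C(C)(C)C | intermediate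
5 | tert-butyl{[(4Z)-5-iodo-4-[(trimethylsilyl)methyl]pent-4-en-1-yl]oxy}dimethylsilane | I/C=C(\C[Si](C)(C)C)CCCO[Si](C)(C)C(C)(C)C | intermediate
6 | (4Z)-5-iodo-4-[(trimethylsilyl)methyl]pent-4-en-1-ol | I/C=C(\C[Si](C)(C)C)CCCO | intermediate
7 | ethyl 2-(triphenylphosphoranylidene)propanoate | CCOC(=O)C(C)=P(c1ccccc1)(c1ccccc1)c1ccccc1 | starting material
8 | (4Z)-5-iodo-4-[(trimethylsilyl)methyl]pent-4-enal | I/C=C(\C[Si](C)(C)C)CCC=O | intermediate
9 | ethyl (2E,6Z)-7-iodo-2-methyl-6-[(trimethylsilyl)methyl]hepta-2,6-dienoate | CCOC(=O)/C(C)=C/CC/C(C[Si](C)(C)C)=C/I | intermediate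
10 | (2E,6Z)-7-iodo-2-methyl-6-[(trimethylsilyl)methyl]hepta-2,6-dien-1-ol | OC/C(C)=C/CC/C(C[Si](C)(C)C)=C/I | intermediate
11 | (3-ethoxy-3-oxopropyl)zinc bromide | CCOC(=O)CC[Zn]Br | starting material
12 | ethyl (4Z,8E)-10-hydroxy-9-methyl-5-[(trimethylsilyl)methyl]deca-4,8-dienoate | CCOC(=O)CC/C=C(\C[Si](C)(C)C)CC/C=C(\C)CO | intermediate
13 | ethyl (4Z)-7-[(2R,3R)-3-(hydroxymethyl)-3-methyloxiran-2-yl]-5-[(trimethylsilyl)methyl]hept-4-enoate | CCOC(=O)CC/C=C(\C[Si](C)(C)C)CC[C@H]1O[C@]1(C)CO | intermediate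
14 | ethyl (4Z)-7-[(2R,3R)-3-({[tert-butyl(diphenyl)silyl]oxy}methyl)-3-methyloxiran-2-yl]-5-[(trimethylsilyl)methyl]hept-4-enoate | CCOC(=O)CC/C=C(\C[Si](C)(C)C)CC[C@H]1O[C@]1(C)CO[Si](c2ccccc2)(c3ccccc3)C(C)(C)C | intermediate
15 | ethyl 3-[(1S,2S,3R)-2-({[tert-butyl(diphenyl)silyl]oxy}methyl)-3-hydroxy-2-methyl-6-methylidenecyclohexyl]propanoate | C=C1CC[C@@H](O)[C@](C)(CO[Si](c2ccccc2)(c3ccccc3)C(C)(C)C)[C@H]1CCC(=O)OCC | intermediate
16 | ethyl 3-[(1S,2S,3R)-2-({[tert-butyl(diphenyl)silyl]oxy}methyl)-2-methyl-6-methylidene-3-(phenoxycarbonothioyloxy)cyclohexyl]propanoate | C=C1CC[C@@H](OC(=S)Oc2ccccc2)[C@](C)(CO[Si](c3ccccc3)(c4ccccc4)C(C)(C)C)[C@H]1CCC(=O)OCC | intermediate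
17 | ethyl 3-[(1S,2S)-2-({[tert-butyl(diphenyl)silyl]oxy}methyl)-2-methyl-6-methylidenecyclohexyl]propanoate | C=C1CCC[C@](C)(CO[Si](c2ccccc2)(c3ccccc3)C(C)(C)C)[C@H]1CCC(=O)OCC | intermediate
18 | 3-[(1S,2S)-2-({[tert-butyl(diphenyl)silyl]oxy}methyl)-2-methyl-6-methylidenecyclohexyl]-N-methoxy-N-methylpropanamide | C=C1CCC[C@](C)(CO[Si](c2ccccc2)(c3ccccc3)C(C)(C)C)[C@H]1CCC(=O)N(C)OC | intermediate
19 | lithium (trimethylsilyl)acetylide | [Li]C#C[Si](C)(C)C | starting material
20 | 5-[(1S,2S)-2-({[tert-butyl(diphenyl)silyl]oxy}methyl)-2-methyl-6-methylidenecyclohexyl]-1-(trimethylsilyl)pent-1-yn-3-one | C=C1CCC[C@](C)(CO[Si](c2ccccc2)(c3ccccc3)C(C)(C)C)[C@H]1CCC(=O)C#C[Si](C)(C)C | intermediate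
21 | tert-butyl{[(1S,2S)-1-methyl-3-methylidene-2-(2-{2-[(trimethylsilyl)ethynyl]-1,3-dioxolan-2-yl}ethyl)cyclohexyl]methoxy}diphenylsilane | C=C1CCC[C@](C)(CO[Si](c2ccccc2)(c3ccccc3)C(C)(C)C)[C@H]1CCC4(OCCO4)C#C[Si](C)(C)C | intermediate
22 | tert-butyl({(1S,2S)-2-[2-(2-ethynyl-1,3-dioxolan-2-yl)ethyl]-1-methyl-3-methylidenecyclohexyl}methoxy)diphenylsilane | C=C1CCC[C@](C)(CO[Si](c2ccccc2)(c3ccccc3)C(C)(C)C)[C@H]1CCC4(OCCO4)C#C | intermediate
23 | ethyl chloroformate | CCOC(=O)Cl | starting material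
24 | lithium acetylide of 22 | C=C1CCC[C@](C)(CO[Si](c2ccccc2)(c3ccccc3)C(C)(C)C)[C@H]1CCC4(OCCO4)C#C[Li] | intermediate
25 | ethyl 3-{2-[2-((1S,2S)-2-({[tert-butyl(diphenyl)silyl]oxy}methyl)-2-methyl-6-methylidenecyclohexyl)ethyl]-1,3-dioxolan-2-yl}prop-2-ynoate (key-step precursor) | C=C1CCC[C@](C)(CO[Si](c2ccccc2)(c3ccccc3)C(C)(C)C)[C@H]1CCC4(OCCO4)C#CC(=O)OCC | intermediate
26 | ethyl (2Z)-[(4a'S,5'S,8a'R)-5'-({[tert-butyl(diphenyl)silyl]oxy}methyl)-5',8a'-dimethyloctahydro-1'H-spiro[1,3-dioxolane-2,2'-naphthalen]-1'-ylidene]acetate (trans-decalin; C8 dioxolane; C9=C11; 4S,5S,10R in labdane numbering; key-step product) | CCOC(=O)/C=C1/[C@]2(C)CCC[C@](C)(CO[Si](c3ccccc3)(c4ccccc4)C(C)(C)C)[C@H]2CCC15OCCO5 | intermediate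
27 | (2Z)-2-[(4a'S,5'S,8a'R)-5'-({[tert-butyl(diphenyl)silyl]oxy}methyl)-5',8a'-dimethyloctahydro-1'H-spiro[1,3-dioxolane-2,2'-naphthalen]-1'-ylidene]ethan-1-ol | OC/C=C1/[C@]2(C)CCC[C@](C)(CO[Si](c3ccccc3)(c4ccccc4)C(C)(C)C)[C@H]2CCC15OCCO5 | intermediate
28 | C12 tert-butyldiphenylsilyl ether of 27 | CC(C)(C)[Si](c6ccccc6)(c7ccccc7)OC/C=C1/[C@]2(C)CCC[C@](C)(CO[Si](c3ccccc3)(c4ccccc4)C(C)(C)C)[C@H]2CCC15OCCO5 | intermediate
29 | (1Z,4aS,5S,8aR)-1-(2-{[tert-butyl(diphenyl)silyl]oxy}ethylidene)-5-({[tert-butyl(diphenyl)silyl]oxy}methyl)-5,8a-dimethyloctahydronaphthalen-2(1H)-one | CC(C)(C)[Si](c6ccccc6)(c7ccccc7)OC/C=C1/[C@]2(C)CCC[C@](C)(CO[Si](c3ccccc3)(c4ccccc4)C(C)(C)C)[C@H]2CCC1=O | intermediate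
30 | methyllithium | [Li]C | starting material
31 | (1Z,2R,4aS,5S,8aR)-1-(2-{[tert-butyl(diphenyl)silyl]oxy}ethylidene)-5-({[tert-butyl(diphenyl)silyl]oxy}methyl)-2,5,8a-trimethyldecahydronaphthalen-2-ol | CC(C)(C)[Si](c6ccccc6)(c7ccccc7)OC/C=C1/[C@]2(C)CCC[C@](C)(CO[Si](c3ccccc3)(c4ccccc4)C(C)(C)C)[C@H]2CC[C@@]1(C)O | intermediate
32 | (1R,2R,4aS,5S,8aR)-1-(2-{[tert-butyl(diphenyl)silyl]oxy}ethyl)-5-({[tert-butyl(diphenyl)silyl]oxy}methyl)-2,5,8a-trimethyldecahydronaphthalen-2-ol | CC(C)(C)[Si](c6ccccc6)(c7ccccc7)OCC[C@@H]1[C@]2(C)CCC[C@](C)(CO[Si](c3ccccc3)(c4ccccc4)C(C)(C)C)[C@H]2CC[C@@]1(C)O | intermediate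
33 | (1R,2R,4aS,5S,8aR)-1-(2-hydroxyethyl)-5-(hydroxymethyl)-2,5,8a-trimethyldecahydronaphthalen-2-ol | OCC[C@@H]1[C@]2(C)CCC[C@](C)(CO)[C@H]2CC[C@@]1(C)O | intermediate
34 | (1R,2R,4aS,5S,8aR)-5-(hydroxymethyl)-1-(2-iodoethyl)-2,5,8a-trimethyldecahydronaphthalen-2-ol | ICC[C@@H]1[C@]2(C)CCC[C@](C)(CO)[C@H]2CC[C@@]1(C)O | intermediate
35 | 2-chlorobuta-1,3-diene | C=CC(Cl)=C | starting material
36 | (1R,2R,4aS,5S,8aR)-5-(hydroxymethyl)-2,5,8a-trimethyl-1-(3-methylidenepent-4-en-1-yl)decahydronaphthalen-2-ol | C=CC(=C)CC[C@@H]1[C@]2(C)CCC[C@](C)(CO)[C@H]2CC[C@@]1(C)O | intermediate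
37 | [bis(2,2,2-trifluoroethoxy)phosphoryl]acetic acid | OC(=O)CP(=O)(OCC(F)(F)F)OCC(F)(F)F | starting material
38 | C18 [bis(2,2,2-trifluoroethoxy)phosphoryl]acetate of 36 | C=CC(=C)CC[C@@H]1[C@]2(C)CCC[C@](C)(COC(=O)CP(=O)(OCC(F)(F)F)OCC(F)(F)F)[C@H]2CC[C@@]1(C)O | intermediate
39 | 4-{[tert-butyl(dimethyl)silyl]oxy}benzaldehyde | O=Cc1ccc(O[Si](C)(C)C(C)(C)C)cc1 | starting material
40 | potassium salt of the phosphonate carbanion of 38 | C=CC(=C)CC[C@@H]1[C@]2(C)CCC[C@](C)(COC(=O)[CH-]P(=O)(OCC(F)(F)F)OCC(F)(F)F)[C@H]2CC[C@@]1(C)O.[K+] | intermediate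
41 | C18 (2Z)-3-(4-{[tert-butyl(dimethyl)silyl]oxy}phenyl)prop-2-enoate of 36 | C=CC(=C)CC[C@@H]1[C@]2(C)CCC[C@](C)(COC(=O)/C=C\c3ccc(O[Si](C)(C)C(C)(C)C)cc3)[C@H]2CC[C@@]1(C)O | intermediate
42 | [(1S,4aR,5R,6R,8aS)-6-hydroxy-1,4a,6-trimethyl-5-(3-methylidenepent-4-en-1-yl)decahydronaphthalen-1-yl]methyl (2Z)-3-(4-hydroxyphenyl)prop-2-enoate (4S,5S,8R,9R,10R in labdane numbering) | C=CC(=C)CC[C@@H]1[C@]2(C)CCC[C@](C)(COC(=O)/C=C\c3ccc(O)cc3)[C@H]2CC[C@@]1(C)O | target

Total step count: 28. Longest linear sequence: 28 steps (1 → 42); all other starting materials are used as purchased.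

Steps most likely to fail

Step 17. The C10 radical may be reduced to the saturated methyl compound before it closes the ring, the vinyl radical may abstract a dioxolane hydrogen, or the ring may close with poor trans/cis control. The fallback sets out from 25 and generates the same radical with no hydride donor present. Mukaiyama hydration of 25 (Co(acac)2, PhSiH3, O2, i-PrOH; then PPh3) would give the tertiary C10 alcohol F1 as an inconsequential epimer mixture. Methyl chlorooxoacetate, Et3N and DMAP would give the methyl oxalate F2, and one equivalent of CsOH in THF–water the cesium oxalate F3. Blue-light irradiation with [Ir(dF(CF3)ppy)2(dtbbpy)]PF6 in DME–DMF–water would expel two molecules of CO2, and the tertiary radical would close onto C9, returning to the route at 26.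

Step 22. The catalyst may fail to engage the alkene on the face crowded by the C10 methyl, which would mean slow turnover or undirected delivery of hydrogen to the opposite face. The fallback sets out from 31 and delivers the hydrogen through a covalent tether. Silylation of the tertiary hydroxyl with ClSiMe2H (Et3N, DMAP) would give the hydrodimethylsilyl ether F4. Intramolecular hydrosilylation (H2PtCl6 cat., toluene, 60 °C) would close the 1-oxa-2-silacyclopentane F5, with silicon on C11 and hydrogen on C9 on the face of the C8 oxygen. n-Bu4NF (THF, 60 °C) would remove both silyl ethers and trigger Peterson elimination of the β-oxysilane to the C9 vinyl diol F6. Hydroboration with 9-BBN and oxidation with NaBO3 would restore the C12 hydroxyl, returning to the route at 33.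

Step 25. The coupling may stall because two magnesium alkoxides aggregate the dienyl Grignard reagent, the iodide may be reduced or eliminated, or the reagent may couple through its allenic terminus. The fallback sets out from 34 and builds the diene in two steps. Displacement of the iodide by LiC≡CH·H2NCH2CH2NH2 (DMSO, rt) would give the terminal alkyne F7. Ethylene–alkyne cross-metathesis (second-generation Grubbs catalyst, ethylene 1 atm, CH2Cl2) would convert it into the 2-substituted 1,3-butadiene, returning to the route at 36.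

Further compounds
F1 | step 17 | ethyl 3-{2-[2-((1R,2S)-2-({[tert-butyl(diphenyl)silyl]oxy}methyl)-6-hydroxy-2,6-dimethylcyclohexyl)ethyl]-1,3-dioxolan-2-yl}prop-2-ynoate (both C6 epimers) | CC1(O)CCC[C@](C)(CO[Si](c2ccccc2)(c3ccccc3)C(C)(C)C)[C@H]1CCC4(OCCO4)C#CC(=O)OCC
F2 | step 17 | methyl oxalate of F1 | CC1(OC(=O)C(=O)OC)CCC[C@](C)(CO[Si](c2ccccc2)(c3ccccc3)C(C)(C)C)[C@H]1CCC4(OCCO4)C#CC(=O)OCC
F3 | step 17 | cesium oxalate of F1 | CC1(OC(=O)C(=O)[O-])CCC[C@](C)(CO[Si](c2ccccc2)(c3ccccc3)C(C)(C)C)[C@H]1CCC4(OCCO4)C#CC(=O)OCC.[Cs+]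
F4 | step 22 | C8 O-(dimethylsilyl) ether of 31 | CC(C)(C)[Si](c6ccccc6)(c7ccccc7)OC/C=C1/[C@]2(C)CCC[C@](C)(CO[Si](c3ccccc3)(c4ccccc4)C(C)(C)C)[C@H]2CC[C@@]1(C)O[SiH](C)C
F5 | step 22 | 1-oxa-2-silacyclopentane fused at C8–C9 (Si on C11; H-9 syn to the C8 oxygen) | CC(C)(C)[Si](c6ccccc6)(c7ccccc7)OCC8[C@@H]1[C@]2(C)CCC[C@](C)(CO[Si](c3ccccc3)(c4ccccc4)C(C)(C)C)[C@H]2CC[C@@]1(C)O[Si]8(C)C
F6 | step 22 | (1R,2R,4aS,5S,8aR)-1-ethenyl-5-(hydroxymethyl)-2,5,8a-trimethyldecahydronaphthalen-2-ol | C=C[C@@H]1[C@]2(C)CCC[C@](C)(CO)[C@H]2CC[C@@]1(C)O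
F7 | step 25 | (1R,2R,4aS,5S,8aR)-1-(but-3-yn-1-yl)-5-(hydroxymethyl)-2,5,8a-trimethyldecahydronaphthalen-2-ol | C#CCC[C@@H]1[C@]2(C)CCC[C@](C)(CO)[C@H]2CC[C@@]1(C)O
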